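**Retrosynthetic overview**

1. The target is an all-trans cyclobutane (both aryl groups on one face, both carboxyl carbons on the other), formally the head-to-tail dimer of rosmarinic acid and 4-coumaric acid; the (R)-lactate ester and its stereocentre are taken intact from (R)-rosmarinic acid.
2. Key disconnection: the ring bond C1–C2 (CH–CO2H to CH–C6H4OH) is made by cutting a nitrogen atom out of a pyrrolidine in which N bridges these two carbons (1,1-diazene → N2 + 1,4-biradical → cyclobutane). Enabling feature: C1 bears a carboxyl group and C2 an aryl group, so C1–N–C2 is the retron of a glycine-imine azomethine ylide, and both carbons give stabilised radicals once N2 is lost.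
3. The pyrrolidine is assembled from three pieces (glycine benzyl ester, 4-(benzyloxy)benzaldehyde, protected rosmarinate) by an exo-selective Cu-catalysed [3+2] cycloaddition that fixes C2, C3 and C4.
4. C1, the one centre a chelated ylide cannot deliver correctly, is inverted after the contraction by thermodynamic epimerisation while the lactate carboxyl is a carboxylate; hydrogenolysis ends the route.
5. Ring order: temporary pyrrolidine (step 4) → cyclobutane (step 5).

Key step: step 5

Remark on numbering: cyclobutane C1 = CH–CO2H (CO2Bn), C2 = CH–(4-oxyphenyl), C3 = CH–CO–O-lactate, C4 = CH–(3,4-dioxyphenyl); pyrrolidine C2, C5, C4, C3 become cyclobutane C1, C2, C3, C4.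

Remark on the ligand: the antipode of DTBM-Segphos that leads to the (2S,3S,4R,5R) adduct is to be fixed in a pilot run; the route is written with the (S)-ligand.

**Route**

Step 1
Reactants: 1 (R)-rosmarinic acid
Product: 2 4-methoxybenzyl (R)-rosmarinate
Conditions: 4-methoxybenzyl chloride (1.05 equiv), KHCO3 (1.2 equiv), NaI (10 mol%), DMF, rt
Reagents that add atoms: 4-methoxybenzyl chloride, COc1ccc(CCl)cc1
Why: Chemoselective SN2 O-alkylation of the carboxylate, since hydrogencarbonate ionises only the carboxylic acid and neither the four phenols nor the acyloxy-bearing stereocentre.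

Step 2
Reactants: 2 4-methoxybenzyl (R)-rosmarinate
Product: 3 4-methoxybenzyl (2R)-3-[3,4-bis(benzyloxy)phenyl]-2-{[(2E)-3-[3,4-bis(benzyloxy)phenyl]prop-2-enoyl]oxy}propanoate
Conditions: BnBr (4.4 equiv), K2CO3 (5 equiv), acetone, 45 °C
Reagents that add atoms: benzyl bromide, BrCc1ccccc1
Why: Williamson ether synthesis on the four phenoxides under heterogeneous carbonate conditions that should not enolise the α-acyloxy ester, so the (R) centre and the (E)-alkene are kept.

Step 3
Reactants: 4 glycine benzyl ester hydrochloride; 5 4-(benzyloxy)benzaldehyde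
Product: 6 benzyl N-[(E)-4-(benzyloxy)benzylidene]glycinate
Conditions: Et3N (1.05 equiv), MgSO4, CH2Cl2, rt; filtered, concentrated, used crude
Reagents that add atoms: none
Why: Imine condensation of the liberated amino ester with the aldehyde, driven by the drying agent, to the (E)-aldimine.

Step 4
Reactants: 3 protected rosmarinate; 6 benzyl N-[(E)-4-(benzyloxy)benzylidene]glycinate (1.5 equiv)
Product: 7 2-benzyl 4-{(2R)-3-[3,4-bis(benzyloxy)phenyl]-1-[(4-methoxybenzyl)oxy]-1-oxopropan-2-yl} (2S,3S,4R,5R)-3-[3,4-bis(benzyloxy)phenyl]-5-[4-(benzyloxy)phenyl]pyrrolidine-2,4-dicarboxylate (exo adduct: 2-CO2Bn, 3-aryl and 5-aryl on one face, 4-ester on the other)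
Conditions: Cu(CH3CN)4PF6 (5 mol%), (S)-DTBM-Segphos (5.5 mol%), Et3N (15 mol%), THF, −20 °C → rt
Reagents that add atoms: none
Why: Catalytic asymmetric 1,3-dipolar cycloaddition of the N,O-chelated (W-shaped) copper azomethine ylide of 6: the ylide α-carbon bonds to the β-carbon of the enoate (regiochemistry), chelation gives 2,5-cis, the (E)-alkene gives 3,4-trans, the bulky bisphosphine pushes the ester of 3 away from the metal (exo mode: 4,5-trans, the two aryl groups cis) and shields one face of the ylide, so the (2S,3S,4R,5R) adduct should result while the remote lactate centre (weak, catalytic base) is untouched.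

Step 5
Reactants: 7 exo pyrrolidine
Product: 10 1-benzyl 3-{(2R)-3-[3,4-bis(benzyloxy)phenyl]-1-[(4-methoxybenzyl)oxy]-1-oxopropan-2-yl} (1S,2R,3S,4S)-4-[3,4-bis(benzyloxy)phenyl]-2-[4-(benzyloxy)phenyl]cyclobutane-1,3-dicarboxylate (CO2Bn at C1 cis to both aryl groups), via 1,1-diazene 8 (not isolated), via 1,4-biradical 9 (not isolated)
Conditions: PhI(OH)OTs (2.5 equiv), H2NCO2NH4 (8 equiv), CF3CH2OH, 80 °C
Reagents that add atoms: none
Why: PhI(OH)OTs and ammonia (from the carbamate) form an iodonitrene that aminates the pyrrolidine nitrogen to the 1,1-diazene 8, which loses N2 to the singlet 1,4-biradical 9 (ester-stabilised radical at C1, 4-(benzyloxy)benzyl radical at C2) whose two ends couple to the C1–C2 bond. The closest known reaction type is the iodonitrene-mediated contraction of 2,5-disubstituted pyrrolidines to cyclobutanes (nitrogen extrusion from a 1,1-diazene). The four-membered ring closes by radical–radical recombination of the 1,4-biradical, a 1,4-closure outside the polar exo/endo rules. C1 and C2 are the only centres that pass through radicals, and both should be re-formed with retention of the pyrrolidine C2 and C5 configurations, because collapse of the singlet biradical is faster than rotation about C1–C4 and C2–C3, while C3 and C4 are not touched. The step needs ring closure to win over β-scission of the C3–C4 bond (two cinnamate-type alkenes) and N-amination to win over attack of the trivalent iodine reagent on the alkoxyarenes. The ester at C1 and the aryl group at C2 make N2 loss fast and the biradical short-lived, and the excess of ammonium carbamate in CF3CH2OH turns the iodane quickly into the nitrogen-transfer species, conditions known to tolerate alkoxyaryl pyrrolidines of this class.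

Step 6
Reactants: 10 cyclobutane with 4-methoxybenzyl ester
Product: 11 free lactic acid: (2R)-3-[3,4-bis(benzyloxy)phenyl]-2-acyloxypropanoic acid whose acyl group is the (1S,2R,3S,4S) cyclobutane of 10 (C1 CO2Bn still cis to both aryl groups)
Conditions: CF3CO2H (10 vol%), anisole (5 equiv), CH2Cl2, 0 °C
Reagents that add atoms: none
Why: Acidolysis of the 4-methoxybenzyl ester through the stabilised benzylic cation, trapped by anisole (Friedel–Crafts alkylation), under conditions to which benzyl ethers, the benzyl ester and all stereocentres are inert.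

Step 7
Reactants: 11 free lactic acid (C1-epi)
Product: 12 all-trans acid: C1 epimer of 11, ring configuration (1R,2R,3S,4S), CO2Bn at C1 and acyl lactate at C3 on the face opposite to both aryl groups
Conditions: KOtBu (2.5 equiv), t-BuOH/THF (1:4), 0 °C → rt; then 1 M HCl
Reagents that add atoms: none
Why: Base-mediated thermodynamic epimerisation through the C1 ester enolate: the CO2Bn group leaves the face that carries both neighbouring aryl groups for the all-trans arrangement, C3 is already in its favoured configuration, the lactate α-CH is protected because its carboxyl is a carboxylate, tert-butoxide is too hindered to transesterify, and retro-Michael ring opening is stereoelectronically disfavoured because the enolate π system at C1 is nearly orthogonal to the C2–C3 bond.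

Step 8
Reactants: 12 all-trans acid
Product: 13 (1R,2R,3S,4S)-3-{[(1R)-1-carboxy-2-(3,4-dihydroxyphenyl)ethoxy]carbonyl}-4-(3,4-dihydroxyphenyl)-2-(4-hydroxyphenyl)cyclobutane-1-carboxylic acid (CNP0270917.1)
Conditions: H2 (1 atm), Pd/C (10 wt%), THF/MeOH (1:1), rt, under argon on work-up
Reagents that add atoms: none
Why: Catalytic hydrogenolysis of five aryl benzyl ethers and the benzyl ester, which should leave the cyclobutane C–C bonds, the non-benzylic lactate ester and all five stereocentres untouched.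

**Compound list**

1 | (R)-rosmarinic acid | O=C(O[C@H](Cc1ccc(O)c(O)c1)C(=O)O)/C=C/c1ccc(O)c(O)c1 | starting material
2 | 4-methoxybenzyl (R)-rosmarinate | O=C(O[C@H](Cc1ccc(O)c(O)c1)C(=O)OCc1ccc(OC)cc1)/C=C/c1ccc(O)c(O)c1 | intermediate
3 | 4-methoxybenzyl tetra-O-benzyl-(R)-rosmarinate | O=C(O[C@H](Cc1ccc(OCc2ccccc2)c(OCc2ccccc2)c1)C(=O)OCc1ccc(OC)cc1)/C=C/c1ccc(OCc2ccccc2)c(OCc2ccccc2)c1 | intermediate
4 | glycine benzyl ester hydrochloride | Cl.NCC(=O)OCc1ccccc1 | starting material
5 | 4-(benzyloxy)benzaldehyde | O=Cc1ccc(OCc2ccccc2)cc1 | starting material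
6 | benzyl N-[(E)-4-(benzyloxy)benzylidene]glycinate | O=C(OCc1ccccc1)C/N=C/c1ccc(OCc2ccccc2)cc1 | intermediate
7 | (2S,3S,4R,5R) exo pyrrolidine | O=C(OCc1ccccc1)[C@H]1N[C@@H](c2ccc(OCc3ccccc3)cc2)[C@H](C(=O)O[C@H](Cc2ccc(OCc3ccccc3)c(OCc3ccccc3)c2)C(=O)OCc2ccc(OC)cc2)[C@H]1c1ccc(OCc2ccccc2)c(OCc2ccccc2)c1 | intermediate
8 | 1,1-diazene of 7 | O=C(OCc1ccccc1)[C@H]1[N+](=[N-])[C@@H](c2ccc(OCc3ccccc3)cc2)[C@H](C(=O)O[C@H](Cc2ccc(OCc3ccccc3)c(OCc3ccccc3)c2)C(=O)OCc2ccc(OC)cc2)[C@H]1c1ccc(OCc2ccccc2)c(OCc2ccccc2)c1 | intermediate (not isolated)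
9 | 1,4-biradical (radicals at C1 and C2, C3 and C4 as in 7) | O=C(OCc1ccccc1)[CH][C@H](c1ccc(OCc2ccccc2)c(OCc2ccccc2)c1)[C@@H](C(=O)O[C@H](Cc1ccc(OCc2ccccc2)c(OCc2ccccc2)c1)C(=O)OCc1ccc(OC)cc1)[CH]c1ccc(OCc2ccccc2)cc1 | intermediate (not isolated)
10 | (1S,2R,3S,4S) cyclobutane, C1-epi, 4-methoxybenzyl ester | O=C(OCc1ccccc1)[C@H]1[C@@H](c2ccc(OCc3ccccc3)cc2)[C@H](C(=O)O[C@H](Cc2ccc(OCc3ccccc3)c(OCc3ccccc3)c2)C(=O)OCc2ccc(OC)cc2)[C@H]1c1ccc(OCc2ccccc2)c(OCc2ccccc2)c1 | intermediate
11 | (1S,2R,3S,4S) cyclobutane, C1-epi, free lactic acid | O=C(OCc1ccccc1)[C@H]1[C@@H](c2ccc(OCc3ccccc3)cc2)[C@H](C(=O)O[C@H](Cc2ccc(OCc3ccccc3)c(OCc3ccccc3)c2)C(=O)O)[C@H]1c1ccc(OCc2ccccc2)c(OCc2ccccc2)c1 | intermediate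
12 | (1R,2R,3S,4S) all-trans cyclobutane, free lactic acid | O=C(OCc1ccccc1)[C@@H]1[C@@H](c2ccc(OCc3ccccc3)cc2)[C@H](C(=O)O[C@H](Cc2ccc(OCc3ccccc3)c(OCc3ccccc3)c2)C(=O)O)[C@H]1c1ccc(OCc2ccccc2)c(OCc2ccccc2)c1 | intermediate
13 | CNP0270917.1 | O=C(O)[C@@H]1[C@@H](c2ccc(O)cc2)[C@H](C(=O)O[C@H](Cc2ccc(O)c(O)c2)C(=O)O)[C@H]1c1ccc(O)c(O)c1 | target

**Step count and risks**

Total step count: 8. Longest linear sequence: 7 (steps 1, 2, 4, 5, 6, 7, 8).

Step 4 – what may go wrong: the sluggish β-aryl enoate may react through the endo transition state or with weak facial bias, which would place the two aryl groups trans, an error no later step can repair. Fallback: only the cis relation of the aryl groups must come from the cycloaddition, because step 7 can invert both ester-bearing carbons. Setting out from 3, triplet-sensitised E→Z isomerisation (fac-Ir(ppy)3, blue light, MeCN) should give the (Z)-enoate F1. An endo-selective cycloaddition of F1 with 6 (AgOAc, chiral P,N ligand such as QUINAP in the suitable antipode, iPr2NEt, THF) should transfer the (Z) geometry, as it does for maleates, and give the all-cis pyrrolidine F2. Contraction as in step 5 should give the all-cis cyclobutane F3, and CF3CO2H/anisole the acid F4. KOtBu under the conditions of step 7 should then epimerise C1 and C3 together, so the sequence comes back to the route at 12.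

Step 5 – what may go wrong: β-scission of the biradical at 80 °C, oxidative attack of the trivalent iodine reagent on the dialkoxyarene rings, or ammonolysis of the activated lactate ester may outrun clean contraction. Fallback: generate the same diazene stepwise and cold, without an iodane. Setting out from 7, nitrosation (t-BuONO, CH2Cl2) should give the N-nitrosopyrrolidine F5, and reduction (Zn, AcOH, 0 °C) the 1-aminopyrrolidine F6. Oxidation of this 1,1-disubstituted hydrazine (t-BuOCl, Et3N, −78 °C → rt, or HgO) should form the diazene 8, which loses N2 on warming, and the sequence comes back at 10.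

Step 7 – what may go wrong: equilibration at C1 may be accompanied by acyl cleavage or migration at the hindered lactate ester, by partial inversion at the lactate centre if carboxylate formation is incomplete, or by slow, incomplete epimerisation. Fallback: correct C1 before any lactate unit is present. Setting out from 6, Wittig olefination of commercial 3,4-bis(benzyloxy)benzaldehyde with tert-butyl (triphenylphosphoranylidene)acetate gives tert-butyl (E)-3-[3,4-bis(benzyloxy)phenyl]acrylate F7. The cycloaddition of step 4 with 6 should give the exo pyrrolidine F8, and the contraction of step 5 the C1-epi cyclobutane diester F9. NaOBn in BnOH/THF (degenerate transesterification at C1, inert tert-butyl ester) should equilibrate it to the all-trans diester F10, and CF3CO2H/CH2Cl2 should free the C3 acid F11. Steglich esterification (EDC·HCl, DMAP, CH2Cl2) with benzyl (R)-3-[3,4-bis(benzyloxy)phenyl]-2-hydroxypropanoate F12 (from commercial sodium (R)-danshensu, BnBr, K2CO3, DMF) should give the heptabenzyl compound F13. Hydrogenolysis as in step 8 comes back to the route at 13.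

**Further compounds**

F1 | step 4 | 4-methoxybenzyl tetra-O-benzyl-(R)-rosmarinate, (Z)-isomer | O=C(O[C@H](Cc1ccc(OCc2ccccc2)c(OCc2ccccc2)c1)C(=O)OCc1ccc(OC)cc1)/C=C\c1ccc(OCc2ccccc2)c(OCc2ccccc2)c1
F2 | step 4 | (2S,3S,4S,5R) all-cis pyrrolidine (C4 epimer of 7) | O=C(OCc1ccccc1)[C@H]1N[C@@H](c2ccc(OCc3ccccc3)cc2)[C@@H](C(=O)O[C@H](Cc2ccc(OCc3ccccc3)c(OCc3ccccc3)c2)C(=O)OCc2ccc(OC)cc2)[C@H]1c1ccc(OCc2ccccc2)c(OCc2ccccc2)c1
F3 | step 4 | all-cis cyclobutane (C3 epimer of 10) | O=C(OCc1ccccc1)[C@H]1[C@@H](c2ccc(OCc3ccccc3)cc2)[C@@H](C(=O)O[C@H](Cc2ccc(OCc3ccccc3)c(OCc3ccccc3)c2)C(=O)OCc2ccc(OC)cc2)[C@H]1c1ccc(OCc2ccccc2)c(OCc2ccccc2)c1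
F4 | step 4 | all-cis cyclobutane, free lactic acid (C3 epimer of 11) | O=C(OCc1ccccc1)[C@H]1[C@@H](c2ccc(OCc3ccccc3)cc2)[C@@H](C(=O)O[C@H](Cc2ccc(OCc3ccccc3)c(OCc3ccccc3)c2)C(=O)O)[C@H]1c1ccc(OCc2ccccc2)c(OCc2ccccc2)c1
F5 | step 5 | N-nitroso derivative of 7 | O=C(OCc1ccccc1)[C@H]1N(N=O)[C@@H](c2ccc(OCc3ccccc3)cc2)[C@H](C(=O)O[C@H](Cc2ccc(OCc3ccccc3)c(OCc3ccccc3)c2)C(=O)OCc2ccc(OC)cc2)[C@H]1c1ccc(OCc2ccccc2)c(OCc2ccccc2)c1
F6 | step 5 | 1-amino derivative of 7 | O=C(OCc1ccccc1)[C@H]1N(N)[C@@H](c2ccc(OCc3ccccc3)cc2)[C@H](C(=O)O[C@H](Cc2ccc(OCc3ccccc3)c(OCc3ccccc3)c2)C(=O)OCc2ccc(OC)cc2)[C@H]1c1ccc(OCc2ccccc2)c(OCc2ccccc2)c1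
F7 | step 7 | tert-butyl (E)-3-[3,4-bis(benzyloxy)phenyl]acrylate | O=C(OC(C)(C)C)/C=C/c1ccc(OCc2ccccc2)c(OCc2ccccc2)c1
F8 | step 7 | 2-benzyl 4-tert-butyl exo pyrrolidine-2,4-dicarboxylate (stereochemistry as in 7) | O=C(OCc1ccccc1)[C@H]1N[C@@H](c2ccc(OCc3ccccc3)cc2)[C@H](C(=O)OC(C)(C)C)[C@H]1c1ccc(OCc2ccccc2)c(OCc2ccccc2)c1
F9 | step 7 | 1-benzyl 3-tert-butyl cyclobutane-1,3-dicarboxylate, C1-epi (as in 10) | O=C(OCc1ccccc1)[C@H]1[C@@H](c2ccc(OCc3ccccc3)cc2)[C@H](C(=O)OC(C)(C)C)[C@H]1c1ccc(OCc2ccccc2)c(OCc2ccccc2)c1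
F10 | step 7 | 1-benzyl 3-tert-butyl cyclobutane-1,3-dicarboxylate, all-trans | O=C(OCc1ccccc1)[C@@H]1[C@@H](c2ccc(OCc3ccccc3)cc2)[C@H](C(=O)OC(C)(C)C)[C@H]1c1ccc(OCc2ccccc2)c(OCc2ccccc2)c1
F11 | step 7 | all-trans cyclobutane C3 acid, C1 benzyl ester | O=C(OCc1ccccc1)[C@@H]1[C@@H](c2ccc(OCc3ccccc3)cc2)[C@H](C(=O)O)[C@H]1c1ccc(OCc2ccccc2)c(OCc2ccccc2)c1
F12 | step 7 | benzyl (R)-3-[3,4-bis(benzyloxy)phenyl]-2-hydroxypropanoate | O[C@H](Cc1ccc(OCc2ccccc2)c(OCc2ccccc2)c1)C(=O)OCc1ccccc1
F13 | step 7 | heptabenzyl derivative of 13 (all-trans) | O=C(OCc1ccccc1)[C@@H]1[C@@H](c2ccc(OCc3ccccc3)cc2)[C@H](C(=O)O[C@H](Cc2ccc(OCc3ccccc3)c(OCc3ccccc3)c2)C(=O)OCc2ccccc2)[C@H]1c1ccc(OCc2ccccc2)c(OCc2ccccc2)c1
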